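**Plan**
- Retrosynthesis: the eight phenols are unmasked last. In ring C the C3–OH/C4–H pair, and in ring F the C3'–OH/C4'–H pair, each sit next to an aryl-bearing C2 of the same configuration. Each pyran ring is therefore the hydrate of a flav-3-ene, and both are traced back to the C3=C4 and C3'=C4' alkenes of one bis(flav-3-ene).
- Both alkenes are cut together (double ring-closing metathesis) to a bis(1-arylallyl) ether. Its two C2–O1 bonds are cut (iridium-catalysed allylic etherification) to a bisphenolic 1,1-diarylethene with an ortho vinyl group on ring D. The C4–C6' bond is cut last (aryllithium plus aldehyde, then C=O to C=CH2).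
- Forward: rings A and D both come from 3,4-bis(benzyloxy)-2-hydroxybenzaldehyde and are joined at C4. The two B/E-ring allyl units are attached in one operation, rings C and F close in one operation, and both alkenes are hydrated in one operation.
- Stereochemistry: C2 and C2' come from ligand control in the allylic etherification (same sense at both). C3, C4 and C3' come from syn hydroboration anti to the C2 aryl groups.

Key step: step 15

Assumption: the (Sa,Sc,Sc)-phosphoramidite is taken to give the (S)-configured branched aryl ether in the iridium step; if a trial on phenol 3 shows the opposite sense, the (Ra,Rc,Rc)-ligand is used and nothing else changes.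

**Route**

Step 1
Reactants: 1 2,3,4-trihydroxybenzaldehyde
Product: 2 2,3,4-tris(benzyloxy)benzaldehyde
Conditions: BnBr (3.3 equiv), K2CO3, DMF, 60 °C, N2
Reagents that add atoms: benzyl bromide, BrCc1ccccc1
Why: Williamson etherification of the three phenoxides with excess benzyl bromide should proceed cleanly and masks the air-sensitive pyrogallol unit in the first operation.

Step 2
Reactants: 2 2,3,4-tris(benzyloxy)benzaldehyde
Product: 3 3,4-bis(benzyloxy)-2-hydroxybenzaldehyde
Conditions: MgBr2·OEt2 (2 equiv), toluene/Et2O, reflux; aqueous work-up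
Reagents that add atoms: none
Why: Chelation-directed ether cleavage, in which magnesium held between the formyl oxygen and the ortho ether oxygen activates only the 2-benzyloxy group for attack by bromide, should free the 2-hydroxyl and leave the 3- and 4-benzyl ethers.

Step 3
Reactants: 3 3,4-bis(benzyloxy)-2-hydroxybenzaldehyde
Product: 4 2-(allyloxy)-3,4-bis(benzyloxy)benzaldehyde
Conditions: allyl bromide, K2CO3, DMF, rt
Reagents that add atoms: allyl bromide, C=CCBr
Why: Williamson etherification of the chelated phenol; allyl is chosen because it tolerates aryllithium, oxidant and ylide, cannot migrate to a neighbouring benzylic alkoxide as a silyl group would, and later leaves under neutral palladium catalysis without touching benzyl ethers.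

Step 4
Reactants: 3 3,4-bis(benzyloxy)-2-hydroxybenzaldehyde
Product: 5 3,4-bis(benzyloxy)-5-bromo-2-hydroxybenzaldehyde
Conditions: NBS (1.0 equiv), MeCN, 0 °C
Reagents that add atoms: N-bromosuccinimide, O=C1CCC(=O)N1Br
Why: Electrophilic aromatic bromination should occur only at C5, which is para to the free hydroxyl, ortho to the 4-benzyloxy group and meta to the formyl group.

Step 5
Reactants: 5 3,4-bis(benzyloxy)-5-bromo-2-hydroxybenzaldehyde
Product: 6 2-(allyloxy)-3,4-bis(benzyloxy)-5-bromobenzaldehyde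
Conditions: allyl bromide, K2CO3, DMF, rt
Reagents that add atoms: allyl bromide, C=CCBr
Why: Williamson etherification as in step 3, giving ring D the same phenol protection as ring A so that both are released together in step 13.

Step 6
Reactants: 6 2-(allyloxy)-3,4-bis(benzyloxy)-5-bromobenzaldehyde
Product: 7 1-(allyloxy)-2,3-bis(benzyloxy)-4-bromo-6-vinylbenzene
Conditions: Ph3PCH3Br, KOtBu, THF, 0 °C → rt
Reagents that add atoms: methyltriphenylphosphonium bromide, C[P+](c1ccccc1)(c1ccccc1)c1ccccc1.[Br-]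
Why: Wittig methylenation of the aryl aldehyde installs the ring-D vinyl group, whose inner carbon becomes C4', while the aryl bromide and the allyl ether are inert to the ylide.

Step 7
Reactants: 8 3,4-bis(benzyloxy)benzaldehyde
Product: 9 ethyl (E)-3-[3,4-bis(benzyloxy)phenyl]acrylate
Conditions: Ph3P=CHCO2Et, toluene, 80 °C
Reagents that add atoms: ethyl (triphenylphosphoranylidene)acetate, CCOC(=O)C=P(c1ccccc1)(c1ccccc1)c1ccccc1
Why: Wittig olefination with a stabilised ylide should give the (E)-cinnamate selectively.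

Step 8
Reactants: 9 ethyl (E)-3-[3,4-bis(benzyloxy)phenyl]acrylate
Product: 10 (E)-3-[3,4-bis(benzyloxy)phenyl]prop-2-en-1-ol
Conditions: i-Bu2AlH (2.5 equiv), CH2Cl2, −78 °C; aqueous Rochelle salt
Reagents that add atoms: none
Why: 1,2-Reduction of the enoate by two hydride equivalents at low temperature gives the allylic alcohol without touching the alkene or the benzyl ethers.

Step 9
Reactants: 10 (E)-3-[3,4-bis(benzyloxy)phenyl]prop-2-en-1-ol
Product: 11 (E)-3-[3,4-bis(benzyloxy)phenyl]allyl methyl carbonate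
Conditions: ClCO2Me, pyridine, CH2Cl2, 0 °C
Reagents that add atoms: methyl chloroformate, COC(=O)Cl
Why: O-Acylation with a chloroformate gives the linear allylic methyl carbonate, the usual leaving group for iridium-catalysed allylic substitution.

Step 10
Reactants: 7 1-(allyloxy)-2,3-bis(benzyloxy)-4-bromo-6-vinylbenzene; 4 2-(allyloxy)-3,4-bis(benzyloxy)benzaldehyde
Product: 13 [2-(allyloxy)-3,4-bis(benzyloxy)phenyl][4-(allyloxy)-2,3-bis(benzyloxy)-5-vinylphenyl]methanol (racemic), via aryllithium 12 (not isolated)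
Conditions: n-BuLi (1.05 equiv), THF, −78 °C, 10 min; then 4, −78 → −40 °C; H2O
Reagents that add atoms: none
Why: Bromine–lithium exchange, which at −78 °C should outrun addition of butyllithium to the hindered styrene or attack on the allyl ether, is followed by 1,2-addition of the aryllithium to the aldehyde to form the C4–C6' bond; the carbinol centre forms racemic and is erased in step 11.

Step 11
Reactants: 13 [2-(allyloxy)-3,4-bis(benzyloxy)phenyl][4-(allyloxy)-2,3-bis(benzyloxy)-5-vinylphenyl]methanol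
Product: 14 [2-(allyloxy)-3,4-bis(benzyloxy)phenyl][4-(allyloxy)-2,3-bis(benzyloxy)-5-vinylphenyl]methanone
Conditions: Dess–Martin periodinane, CH2Cl2, rt
Reagents that add atoms: none
Why: Dess–Martin oxidation of the doubly benzylic secondary alcohol to the benzophenone should be fast under near-neutral conditions that spare the styrene and the allyl ethers.

Step 12
Reactants: 14 [2-(allyloxy)-3,4-bis(benzyloxy)phenyl][4-(allyloxy)-2,3-bis(benzyloxy)-5-vinylphenyl]methanone
Product: 15 1-[2-(allyloxy)-3,4-bis(benzyloxy)phenyl]-1-[4-(allyloxy)-2,3-bis(benzyloxy)-5-vinylphenyl]ethene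
Conditions: Ph3PCH3Br, KOtBu, THF, reflux
Reagents that add atoms: methyltriphenylphosphonium bromide, C[P+](c1ccccc1)(c1ccccc1)c1ccccc1.[Br-]
Why: Wittig methylenation of the non-enolisable diaryl ketone, driven by heating with excess ylide, gives the 1,1-diarylethene whose internal carbon becomes C4.

Step 13
Reactants: 15 1-[2-(allyloxy)-3,4-bis(benzyloxy)phenyl]-1-[4-(allyloxy)-2,3-bis(benzyloxy)-5-vinylphenyl]ethene
Product: 16 1-[3,4-bis(benzyloxy)-2-hydroxyphenyl]-1-[2,3-bis(benzyloxy)-4-hydroxy-5-vinylphenyl]ethene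
Conditions: Pd(PPh3)4 (5 mol%), morpholine (10 equiv), THF, 40 °C
Reagents that add atoms: none
Why: Tsuji–Trost deallylation, in which zerovalent palladium ionises each aryl allyl ether to a π-allylpalladium complex that morpholine traps, frees both phenols under neutral conditions that leave the benzyl ethers, the styrene and the acid-sensitive 1,1-diarylethene untouched.

Step 14
Reactants: 16 1-[3,4-bis(benzyloxy)-2-hydroxyphenyl]-1-[2,3-bis(benzyloxy)-4-hydroxy-5-vinylphenyl]ethene; 11 (E)-3-[3,4-bis(benzyloxy)phenyl]allyl methyl carbonate (two equivalents consumed)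
Product: 18 1-{3,4-bis(benzyloxy)-2-[(S)-1-(3,4-bis(benzyloxy)phenyl)allyloxy]phenyl}-1-{2,3-bis(benzyloxy)-4-[(S)-1-(3,4-bis(benzyloxy)phenyl)allyloxy]-5-vinylphenyl}ethene, via dilithium bis(aryloxide) 17 (not isolated)
Conditions: n-BuLi (2.0 equiv), THF, 0 °C; then 11 (3 equiv), [Ir(cod)Cl]2 (4 mol%), (Sa,Sc,Sc)-O,O'-(1,1'-binaphthyl-2,2'-diyl) N,N-bis(1-phenylethyl)phosphoramidite (8 mol%), catalyst pre-activated with n-PrNH2, THF, rt → 40 °C
Reagents that add atoms: none
Why: Iridium-catalysed branched-selective allylic etherification: the cyclometalated iridium–phosphoramidite complex ionises 11 to an allyliridium intermediate that each lithium aryloxide attacks at the aryl-bearing terminus on the face fixed by the ligand, so both new C2 and C2' centres are set (S) by catalyst control with one ligand, and any minor mixed diastereomer is removed by chromatography.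

Step 15
Reactants: 18 1-{3,4-bis(benzyloxy)-2-[(S)-1-(3,4-bis(benzyloxy)phenyl)allyloxy]phenyl}-1-{2,3-bis(benzyloxy)-4-[(S)-1-(3,4-bis(benzyloxy)phenyl)allyloxy]-5-vinylphenyl}ethene
Product: 20 (S)-7,8-bis(benzyloxy)-2-[3,4-bis(benzyloxy)phenyl]-4-{(S)-7,8-bis(benzyloxy)-2-[3,4-bis(benzyloxy)phenyl]-2H-chromen-6-yl}-2H-chromene, via ring-F-closed monochromene 19 (not isolated)
Conditions: second-generation Hoveyda–Grubbs catalyst RuCl2(H2IMes)(=CH-C6H4-2-O-i-Pr) (2 × 5 mol%), 1,4-benzoquinone (20 mol%), toluene (0.005 M), 80 °C, argon sparge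
Reagents that add atoms: none
Why: The ruthenium alkylidene released from the chelated precatalyst first engages the two monosubstituted allyl alkenes, and each resulting carbene adds across its own ortho alkene by [2+2] cycloaddition and cycloreversion with loss of ethene. The closest known reaction type is ring-closing metathesis of 2-vinylaryl and 2-(1-arylvinyl)aryl allyl ethers to 2H-chromenes and 4-substituted 2H-chromenes. Ring F closes first, as a six-membered ring from the lower allyl ether and the ring-D styrene (new C3'=C4' bond); ring C closes second and more slowly, again as a six-membered ring, from the upper allyl ether and the 1,1-diarylethene (new trisubstituted C3=C4 bond). No stereocentre is formed, and the C2 and C2' centres from step 14 are sp3 spectators that cannot epimerise under these neutral conditions. The step needs each carbene to pair with its own ortho alkene and needs no double-bond migration: pairing is secured because the crossed closures would give strained medium-ring cyclophanes and high dilution disfavours intermolecular metathesis, and 1,4-benzoquinone intercepts ruthenium hydrides that would isomerise the allyl ethers to enol ethers.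

Step 16
Reactants: 20 (S)-7,8-bis(benzyloxy)-2-[3,4-bis(benzyloxy)phenyl]-4-{(S)-7,8-bis(benzyloxy)-2-[3,4-bis(benzyloxy)phenyl]-2H-chromen-6-yl}-2H-chromene
Product: 22 octa-O-benzyl ether of 23 (all eight phenolic hydroxyls as benzyl ethers; 3-OH and 3'-OH free; ring C 2,3-trans-3,4-trans; ring F 2,3-trans), via bis(alkylborane) 21 (not isolated)
Conditions: BH3·SMe2 (6 equiv), THF, 0 °C → rt; then 3 M NaOH, 30% H2O2, 0 °C → rt
Reagents that add atoms: hydrogen peroxide, OO
Why: Hydroboration–oxidation: borane adds syn to each chromene alkene from the face opposite the adjacent C2 aryl group with boron on C3 (β to the fused arene and, in ring C, the less substituted carbon), so oxidation with retention gives the 2,3-trans alcohols in both rings and, because hydrogen enters C4 on the face where boron enters C3, the 3,4-trans arrangement in ring C, all three new centres (C3, C4, C3') being controlled by the preset C2 and C2' centres.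

Step 17
Reactants: 22 octa-O-benzyl ether of 23
Product: 23 (2R,3S,4R)-2-(3,4-dihydroxyphenyl)-4-[(2R,3S)-2-(3,4-dihydroxyphenyl)-3,7,8-trihydroxychroman-6-yl]chroman-3,7,8-triol (CNP0111710.1)
Conditions: H2 (1 atm), Pd(OH)2/C, THF/MeOH, rt; filtration and freeze-drying under argon
Reagents that add atoms: none
Why: Hydrogenolysis of the eight aryl benzyl ethers over Pd(OH)2 on carbon should be fast enough at 1 atm that the cyclic benzylic C2–O bonds and the doubly benzylic C4–aryl bond stay intact, and air is excluded on isolation because the 7,8-dihydroxy rings oxidise readily.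

**Compound list**

1 | 2,3,4-trihydroxybenzaldehyde | O=Cc1ccc(O)c(O)c1O | starting material
2 | 2,3,4-tris(benzyloxy)benzaldehyde | O=Cc1ccc(OCc2ccccc2)c(OCc2ccccc2)c1OCc1ccccc1 | intermediate
3 | 3,4-bis(benzyloxy)-2-hydroxybenzaldehyde | O=Cc1ccc(OCc2ccccc2)c(OCc2ccccc2)c1O | intermediate
4 | 2-(allyloxy)-3,4-bis(benzyloxy)benzaldehyde | O=Cc1ccc(OCc2ccccc2)c(OCc2ccccc2)c1OCC=C | intermediate
5 | 3,4-bis(benzyloxy)-5-bromo-2-hydroxybenzaldehyde | O=Cc1cc(Br)c(OCc2ccccc2)c(OCc2ccccc2)c1O | intermediate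
6 | 2-(allyloxy)-3,4-bis(benzyloxy)-5-bromobenzaldehyde | O=Cc1cc(Br)c(OCc2ccccc2)c(OCc2ccccc2)c1OCC=C | intermediate
7 | 1-(allyloxy)-2,3-bis(benzyloxy)-4-bromo-6-vinylbenzene | C=Cc1cc(Br)c(OCc2ccccc2)c(OCc2ccccc2)c1OCC=C | intermediate
8 | 3,4-bis(benzyloxy)benzaldehyde | O=Cc1ccc(OCc2ccccc2)c(OCc2ccccc2)c1 | starting material
9 | ethyl (E)-3-[3,4-bis(benzyloxy)phenyl]acrylate | CCOC(=O)/C=C/c1ccc(OCc2ccccc2)c(OCc2ccccc2)c1 | intermediate
10 | (E)-3-[3,4-bis(benzyloxy)phenyl]prop-2-en-1-ol | OC/C=C/c1ccc(OCc2ccccc2)c(OCc2ccccc2)c1 | intermediate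
11 | (E)-3-[3,4-bis(benzyloxy)phenyl]allyl methyl carbonate | COC(=O)OC/C=C/c1ccc(OCc2ccccc2)c(OCc2ccccc2)c1 | intermediate
12 | [4-(allyloxy)-2,3-bis(benzyloxy)-5-vinylphenyl]lithium | [Li]c1cc(C=C)c(OCC=C)c(OCc2ccccc2)c1OCc1ccccc1 | intermediate (not isolated)
13 | [2-(allyloxy)-3,4-bis(benzyloxy)phenyl][4-(allyloxy)-2,3-bis(benzyloxy)-5-vinylphenyl]methanol (racemic) | OC(c1ccc(OCc2ccccc2)c(OCc2ccccc2)c1OCC=C)c1cc(C=C)c(OCC=C)c(OCc2ccccc2)c1OCc1ccccc1 | intermediate
14 | [2-(allyloxy)-3,4-bis(benzyloxy)phenyl][4-(allyloxy)-2,3-bis(benzyloxy)-5-vinylphenyl]methanone | O=C(c1ccc(OCc2ccccc2)c(OCc2ccccc2)c1OCC=C)c1cc(C=C)c(OCC=C)c(OCc2ccccc2)c1OCc1ccccc1 | intermediate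
15 | 1-[2-(allyloxy)-3,4-bis(benzyloxy)phenyl]-1-[4-(allyloxy)-2,3-bis(benzyloxy)-5-vinylphenyl]ethene | C=C(c1ccc(OCc2ccccc2)c(OCc2ccccc2)c1OCC=C)c1cc(C=C)c(OCC=C)c(OCc2ccccc2)c1OCc1ccccc1 | intermediate
16 | 1-[3,4-bis(benzyloxy)-2-hydroxyphenyl]-1-[2,3-bis(benzyloxy)-4-hydroxy-5-vinylphenyl]ethene | C=C(c1ccc(OCc2ccccc2)c(OCc2ccccc2)c1O)c1cc(C=C)c(O)c(OCc2ccccc2)c1OCc1ccccc1 | intermediate
17 | dilithium bis(aryloxide) of 16 | [Li+].[Li+].C=C(c1ccc(OCc2ccccc2)c(OCc2ccccc2)c1[O-])c1cc(C=C)c([O-])c(OCc2ccccc2)c1OCc1ccccc1 | intermediate (not isolated)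
18 | bis[(S)-1-(3,4-bis(benzyloxy)phenyl)allyl] ether of 16 (metathesis precursor) | C=C[C@H](Oc1c(OCc2ccccc2)c(OCc2ccccc2)ccc1C(=C)c1cc(C=C)c(O[C@@H](C=C)c2ccc(OCc3ccccc3)c(OCc3ccccc3)c2)c(OCc2ccccc2)c1OCc1ccccc1)c1ccc(OCc2ccccc2)c(OCc2ccccc2)c1 | intermediate
19 | monochromene with ring F closed (lower (S)-2H-chromene formed, upper (S)-allyl ether and 1,1-diarylethene still open) | C=C[C@H](Oc1c(OCc2ccccc2)c(OCc2ccccc2)ccc1C(=C)c1cc2C=C[C@@H](c3ccc(OCc4ccccc4)c(OCc4ccccc4)c3)Oc2c(OCc2ccccc2)c1OCc1ccccc1)c1ccc(OCc2ccccc2)c(OCc2ccccc2)c1 | intermediate (not isolated)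
20 | (S)-7,8-bis(benzyloxy)-2-[3,4-bis(benzyloxy)phenyl]-4-{(S)-7,8-bis(benzyloxy)-2-[3,4-bis(benzyloxy)phenyl]-2H-chromen-6-yl}-2H-chromene | C1=C(c2cc3C=C[C@@H](c4ccc(OCc5ccccc5)c(OCc5ccccc5)c4)Oc3c(OCc3ccccc3)c2OCc2ccccc2)c2ccc(OCc3ccccc3)c(OCc3ccccc3)c2O[C@@H]1c1ccc(OCc2ccccc2)c(OCc2ccccc2)c1 | intermediate
21 | bis(alkylborane) with BH2 on C3 and C3' (each trans to its C2 aryl group; H on C4 cis to boron) | B[C@H]1[C@H](c2cc3C[C@H](B)[C@@H](c4ccc(OCc5ccccc5)c(OCc5ccccc5)c4)Oc3c(OCc3ccccc3)c2OCc2ccccc2)c2ccc(OCc3ccccc3)c(OCc3ccccc3)c2O[C@@H]1c1ccc(OCc2ccccc2)c(OCc2ccccc2)c1 | intermediate (not isolated)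
22 | octa-O-benzyl ether of 23 (configuration in space as in 23) | O[C@H]1[C@H](c2cc3C[C@H](O)[C@@H](c4ccc(OCc5ccccc5)c(OCc5ccccc5)c4)Oc3c(OCc3ccccc3)c2OCc2ccccc2)c2ccc(OCc3ccccc3)c(OCc3ccccc3)c2O[C@@H]1c1ccc(OCc2ccccc2)c(OCc2ccccc2)c1 | intermediate
23 | (2R,3S,4R)-2-(3,4-dihydroxyphenyl)-4-[(2R,3S)-2-(3,4-dihydroxyphenyl)-3,7,8-trihydroxychroman-6-yl]chroman-3,7,8-triol | Oc1ccc([C@H]2Oc3c(ccc(O)c3O)[C@@H](c3cc4c(c(O)c3O)O[C@H](c3ccc(O)c(O)c3)[C@@H](O)C4)[C@@H]2O)cc1O | target

**Step count and risks**

Total step count: 17. Longest linear sequence: 13 steps (1, 2, 4, 5, 6, 10, 11, 12, 13, 14, 15, 16, 17); steps 3 and 7–9 are side branches.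

Steps most likely to fail:

Step 14. Both aryloxides are flanked by two ortho substituents, so their attack on the allyliridium intermediate may be slow. Carbonate exchange, formation of the linear cinnamyl ether, stalling at the mono-ether, and ionisation of the electron-rich branched ether (loss of enantiopurity) could then compete. The fallback replaces allylic substitution by an SN2 etherification of a propargylic alcohol. It sets out from 8 and 16 and comes back at 18. Asymmetric zinc alkynylation of 8 (Me2Zn, trimethylsilylacetylene, ProPhenol ligand of the appropriate hand, toluene) should give (S)-1-[3,4-bis(benzyloxy)phenyl]-3-(trimethylsilyl)prop-2-yn-1-ol F1. K2CO3 in MeOH removes silicon to give (R)-1-[3,4-bis(benzyloxy)phenyl]prop-2-yn-1-ol F2; the descriptor changes with loss of silicon, the arrangement in space does not. A double Mitsunobu reaction of 16 with F2 (PPh3, DIAD, THF, 0 °C) should proceed with inversion, a propargylic carbinol being far less prone to SN2' attack or ionisation than an allylic one, and give the bis[(S)-1-arylprop-2-ynyl] ether F3. Semi-hydrogenation of the two terminal alkynes over Pd/CaCO3 poisoned with Pb(OAc)2 and quinoline (H2, 1 atm, EtOAc) then gives 18.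

Step 15. The carbene formed at the upper allyl ether may fail to add across the twisted, hindered 1,1-diarylethene. Ring F would then close alone, while the open carbene decays or moves the allyl double bond into conjugation with oxygen. The fallback forms the same C3=C4 bond by olefin–carbonyl ring closure on the ketone instead of the methylene compound. It sets out from 14 (with 11) and comes back at 20. Deallylation of 14 as in step 13 gives [3,4-bis(benzyloxy)-2-hydroxyphenyl][2,3-bis(benzyloxy)-4-hydroxy-5-vinylphenyl]methanone F4. Etherification as in step 14 gives its bis[(S)-1-arylallyl] ether F5. The ruthenium catalyst of step 15 closes only ring F, from the styrene, to give the chromenyl aryl ketone F6. One equivalent of the alkylidene Mo(=CHCMe2Ph)(=N-2,6-i-Pr2C6H3)[OCMe(CF3)2]2 in benzene at rt should then exchange onto the remaining terminal alkene and olefinate the diaryl ketone intramolecularly, the strong Mo=O bond driving closure of ring C to give 20.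

Step 16. Two different alkenes and three new centres are handled in one operation, so small leaks multiply. Boron may enter partly at the benzylic C4' of ring F or on the face syn to a C2 aryl group, and a C3 borane β to the ring oxygen may eliminate with opening of the pyran ring. The fallback gives up the two-directional hydration and sets C4 by cationic arylation. It sets out from 3 (with 11) and comes back at 22. Wittig methylenation of 3 (2.2 equiv ylide) gives 2,3-bis(benzyloxy)-6-vinylphenol F7. Etherification with 11 as in step 14 gives 1,2-bis(benzyloxy)-3-{[(S)-1-(3,4-bis(benzyloxy)phenyl)allyl]oxy}-4-vinylbenzene F8. Ring-closing metathesis of this unhindered diene gives (S)-7,8-bis(benzyloxy)-2-[3,4-bis(benzyloxy)phenyl]-2H-chromene F9. Hydroboration–oxidation of this single disubstituted alkene gives (2R,3S)-7,8-bis(benzyloxy)-2-[3,4-bis(benzyloxy)phenyl]chroman-3-ol F10. DDQ with 2-ethoxyethanol in CH2Cl2 oxidises C4 to give the 4-(2-ethoxyethoxy) derivative of the flavan-3-ol F11 (C4 epimers, both usable). TMSOTf at −78 °C ionises F11, and an excess of F10 should capture the C4 cation through its C6 (ortho to the 7-benzyloxy group, para to the ring oxygen) on the face trans to the 3-hydroxyl, which gives 22.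

**Further compounds**

F1 | step 14 | (S)-1-[3,4-bis(benzyloxy)phenyl]-3-(trimethylsilyl)prop-2-yn-1-ol | O[C@H](C#C[Si](C)(C)C)c1ccc(OCc2ccccc2)c(OCc2ccccc2)c1
F2 | step 14 | (R)-1-[3,4-bis(benzyloxy)phenyl]prop-2-yn-1-ol | O[C@H](C#C)c1ccc(OCc2ccccc2)c(OCc2ccccc2)c1
F3 | step 14 | bis[(S)-1-(3,4-bis(benzyloxy)phenyl)prop-2-ynyl] ether of 16 | C#C[C@H](Oc1c(OCc2ccccc2)c(OCc2ccccc2)ccc1C(=C)c1cc(C=C)c(O[C@@H](C#C)c2ccc(OCc3ccccc3)c(OCc3ccccc3)c2)c(OCc2ccccc2)c1OCc1ccccc1)c1ccc(OCc2ccccc2)c(OCc2ccccc2)c1
F4 | step 15 | [3,4-bis(benzyloxy)-2-hydroxyphenyl][2,3-bis(benzyloxy)-4-hydroxy-5-vinylphenyl]methanone | O=C(c1ccc(OCc2ccccc2)c(OCc2ccccc2)c1O)c1cc(C=C)c(O)c(OCc2ccccc2)c1OCc1ccccc1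
F5 | step 15 | bis[(S)-1-(3,4-bis(benzyloxy)phenyl)allyl] ether of F4 | C=C[C@H](Oc1c(OCc2ccccc2)c(OCc2ccccc2)ccc1C(=O)c1cc(C=C)c(O[C@@H](C=C)c2ccc(OCc3ccccc3)c(OCc3ccccc3)c2)c(OCc2ccccc2)c1OCc1ccccc1)c1ccc(OCc2ccccc2)c(OCc2ccccc2)c1
F6 | step 15 | {3,4-bis(benzyloxy)-2-[(S)-1-(3,4-bis(benzyloxy)phenyl)allyloxy]phenyl}{(S)-7,8-bis(benzyloxy)-2-[3,4-bis(benzyloxy)phenyl]-2H-chromen-6-yl}methanone | C=C[C@H](Oc1c(OCc2ccccc2)c(OCc2ccccc2)ccc1C(=O)c1cc2C=C[C@@H](c3ccc(OCc4ccccc4)c(OCc4ccccc4)c3)Oc2c(OCc2ccccc2)c1OCc1ccccc1)c1ccc(OCc2ccccc2)c(OCc2ccccc2)c1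
F7 | step 16 | 2,3-bis(benzyloxy)-6-vinylphenol | C=Cc1ccc(OCc2ccccc2)c(OCc2ccccc2)c1O
F8 | step 16 | 1,2-bis(benzyloxy)-3-{[(S)-1-(3,4-bis(benzyloxy)phenyl)allyl]oxy}-4-vinylbenzene | C=C[C@H](Oc1c(OCc2ccccc2)c(OCc2ccccc2)ccc1C=C)c1ccc(OCc2ccccc2)c(OCc2ccccc2)c1
F9 | step 16 | (S)-7,8-bis(benzyloxy)-2-[3,4-bis(benzyloxy)phenyl]-2H-chromene | C1=Cc2ccc(OCc3ccccc3)c(OCc3ccccc3)c2O[C@@H]1c1ccc(OCc2ccccc2)c(OCc2ccccc2)c1
F10 | step 16 | (2R,3S)-7,8-bis(benzyloxy)-2-[3,4-bis(benzyloxy)phenyl]chroman-3-ol | O[C@H]1Cc2ccc(OCc3ccccc3)c(OCc3ccccc3)c2O[C@@H]1c1ccc(OCc2ccccc2)c(OCc2ccccc2)c1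
F11 | step 16 | 4-(2-ethoxyethoxy) derivative of F10 (C2 and C3 as in F10, C4 epimers) | O[C@H]1C(OCCOCC)c2ccc(OCc3ccccc3)c(OCc3ccccc3)c2O[C@@H]1c1ccc(OCc2ccccc2)c(OCc2ccccc2)c1
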